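# Proposed total synthesis of 4-[2-hydroxy-4-methoxy-6-(2-oxopentyl)benzoyloxy]-2-methoxy-6-pentylbenzoic acid (CNP0110448.0) by copper-mediated O-arylation of the ring A carboxylate

## The problem

The target is a depside: the carboxyl carbon of ring A, a 2-hydroxy-4-methoxy-6-(2-oxopentyl)benzoyl unit, is linked through oxygen to C4 of ring B, a 2-methoxy-6-pentylbenzoic acid. Each ring alone is a simple benzenoid, so the difficulty lies almost entirely in how the two are joined. The ring A carboxyl sits between the C2 oxygen and the C6 side chain, which screens its acyl carbon from an incoming phenol. The side-chain ketone also stands in a 1,5 relationship to that carbonyl. Whenever the acyl carbon is made electrophilic while the ketone is free, the enol oxygen can close onto it and give an isocoumarin, expelling whatever was attached. The molecule has no stereocentre, so the task is one of chemoselectivity and order of events only. Three functions will not survive rough treatment: the aryl ester (labile to hydroxide and alkoxide), the ketone next to it, and the ring B carboxylic acid, which has to be unveiled last without touching the depside bond. The opening for the key step lies on ring B: in a 2-methoxy-6-pentylbenzoate, C4–H is the only aromatic C–H flanked by two hydrogens (C3–H and C5–H). A sterically governed C–H borylation therefore marks exactly the carbon that must carry the ester oxygen, and the ring A carboxylate can then react through its unhindered oxygen.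

## Retrosynthesis

**Target 19 back to 18.** The two benzylic C–O bonds are cut last: the benzyl ether on the ring A C2 oxygen and the (3,5-dimethylphenyl)methyl ester on the ring B carboxyl. Both fall in one neutral hydrogenolysis, which the depside ester and the ketone tolerate. Any ester that needs hydroxide or strong acid for removal would compete with the aryl ester, so benzyl-type groups are preferred. The forward step must cleave two C–O bonds without reducing the ketone.

**18 back to 17.** The ketone is returned to its dioxolane. The mask is needed through the union and in the free ring A acid, where a free ketone would lactolise. It is removed before hydrogenolysis so that dilute aqueous acid acts while the ring B carboxyl is still an ester. The forward step is a plain ketal hydrolysis, kept short and cold.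

**17 back to 9 and 16.** The depside is cut at the O–C4 aryl bond of ring B, not at the acyl–oxygen bond. Cutting the acyl–oxygen bond would require an activated derivative of the hindered ring A acid and a ring B phenol. Cutting the aryl–oxygen bond instead makes the carboxylate of 9 the nucleophile and the boronic acid 16 the aryl donor under divalent copper. The acyl carbon is then never attacked and never activated. Both fragments are single benzene rings of comparable size, so the cut is fully convergent. The forward reaction must be chemoselective for the carboxylate oxygen, which the protecting groups of 9 ensure.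

**16 back to 14 through 15.** The C4–B bond is traced to the C4–H bond of ester 14 by iridium-catalysed borylation, with the pinacol boronate 15 cleaved to the boronic acid in the same flask. No phenol at C4 is ever needed. This step dictates the ester group: a plain benzyl ester would offer the catalyst three unhindered C–H bonds on its own phenyl ring. The 3,5-dimethyl analogue has no aromatic C–H without an ortho neighbour and is still removed by hydrogenolysis. The forward reaction must select one C–H bond out of nine aromatic ones, on steric grounds alone.

**14 back to 13, and 13 back to 10 and 11.** The ester comes from O-alkylation of acid 13, which does not involve the crowded acyl carbon. The pentyl chain is cut between its first and second carbons: the dianion 12 of 2-methoxy-6-methylbenzoic acid 10 is alkylated with 1-bromobutane 11. This uses the carboxylate as its own directing and protecting group and removes four carbons in one step.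

**9 back to 8 and 7.** The acid is released from methyl ester 8 by hydroxide, to which the ketal and benzyl ether are inert. The dioxolane of 8 comes from ketone 7. Ketalisation must precede saponification, since a free keto acid would close to the lactol and isocoumarin.

**7 back to 3 and 4.** The bond between the benzylic carbon and the ketone carbonyl is cut. The benzylic anion 5 of toluate 3 adds to N-methoxy-N-methylbutanamide 4, and the chelated adduct 6 holds the ketone oxidation level until work-up. This places the whole side chain in one step on a ring that already has every other substituent.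

**3 back to 2 and 1.** Two O-alkylations of methyl orsellinate 1 remain. The free C4 hydroxyl is methylated first to give 2, then the chelated C2 hydroxyl is benzylated to give 3. The difference in acidity and hydrogen bonding between the two phenols supplies the regiocontrol.

## Roads not taken

**Alternative 1:** The cut lies in the periphery of ring A: the C6–CH2 bond and a lactone C–O bond are formed together. In the forward step 2-(benzyloxy)-4-methoxybenzoic acid A1 and the butyryl sulfoxonium ylide A2 would be coupled under [Cp*RhCl2]2 (trivalent rhodium). Carboxylate-directed metalation at C6 (the only free ortho position), carbene-type insertion and condensation would give 8-(benzyloxy)-6-methoxy-3-propyl-1H-isochromen-1-one A3.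
- Merits: a catalytic step with unambiguous regiochemistry, no cryogenic strong base, and a robust crystalline product.
- Weak points: A3 is the very lactone that the plan must avoid. A ring B phenoxide cannot open it productively, because the enol lactone is the more stable side of that equilibrium. It would have to be opened with methoxide to keto ester 7, then ketalised and saponified exactly as in the chosen route. A1 and A2 each need preparing.
- Comparison: as a way to 7 it is about one step longer than steps 1–3, but operationally simpler. It does nothing for the depside bond, which is the real problem. The chosen plan reaches 7 directly and spends its strategic step on the union.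

**Alternative 2:** Ring B is cut across C1–C2 and C5–C6. In the forward step 1,1-dimethoxy-3-(trimethylsilyloxy)buta-1,3-diene A4 and benzyl oct-2-ynoate A5 would undergo a [4+2] cycloaddition. The ester-bearing alkyne carbon bonds to the acetal terminus, and loss of methanol and of the silyl group would give benzyl 4-hydroxy-2-methoxy-6-pentylbenzoate A6.
- Merits: the whole substitution pattern of ring B arises in one step from acyclic pieces. A plain benzyl ester can be used, since no borylation follows.
- Weak points: a β-alkyl ynoate is a sluggish dienophile and the ketene acetal diene is sensitive to heat and moisture. More seriously, A6 is a phenol, so the union falls back on acyl activation of the screened acid 9.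
- Comparison: for ring B alone this road is shorter, one step against three (steps 6–8). The chosen plan sets against this a union that never activates the hindered carbonyl. A6 could enter that union only after triflation and borylation, which removes the advantage.

**Alternative 3:** Ring A is cut across C1–C2 and C5–C6 after the ester link already exists. In the forward step 1,3-dimethoxy-1-(trimethylsilyloxy)buta-1,3-diene A7 would add across the alkyne of benzyl 2-methoxy-6-pentyl-4-{[4-(2-propyl-1,3-dioxolan-2-yl)but-2-ynoyl]oxy}benzoate A8. Loss of methanol and desilylation would give benzyl 4-{2-hydroxy-4-methoxy-6-[(2-propyl-1,3-dioxolan-2-yl)methyl]benzoyloxy}-2-methoxy-6-pentylbenzoate A9.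
- Merits: the ester bond is made on an unhindered alkynoic acid, and ring A appears with its C2 hydroxyl already free and chelated. In protecting-group economy this is better than the chosen plan.
- Weak points: A8 is an aryl ester of an ynoic acid and so doubly electrophilic, while A7 is a silyl ketene acetal. Conjugate addition followed by acyl substitution, with loss of the ring B phenoxide, competes with cycloaddition. The propargylic CH2 beside the ketal can isomerise to an allene. The ring is built on the most advanced intermediate, and A8 itself needs a ring B phenol and a multi-step ynoic acid.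
- Comparison: like the chosen plan it never activates the hindered acyl carbon. The chosen plan sets against it that each step is a known reaction type on its own substrate class, and that the two fragments are made independently in five and three steps.

Key step: step 9

## Route

Remark on the chemistry: the target has no stereocentre and no stereogenic double bond, so no compound below needs a stereodescriptor. Iodomethane, benzyl bromide and 1-(bromomethyl)-3,5-dimethylbenzene are taken as purchased reagents.

Step 1
Reactants: 1 methyl orsellinate (methyl 2,4-dihydroxy-6-methylbenzoate)
Product: 2 methyl 2-hydroxy-4-methoxy-6-methylbenzoate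
Conditions: MeI (1.1 equiv), K2CO3 (1.1 equiv), acetone, 40 °C
Reagents that add atoms: iodomethane, CI
Why: Williamson etherification; the C2 hydroxyl is hydrogen-bonded to the ester carbonyl and is the poorer nucleophile, so one equivalent of MeI with a mild carbonate base should alkylate the C4 hydroxyl selectively.

Step 2
Reactants: 2 methyl 2-hydroxy-4-methoxy-6-methylbenzoate
Product: 3 methyl 2-(benzyloxy)-4-methoxy-6-methylbenzoate
Conditions: BnBr (1.2 equiv), K2CO3 (2 equiv), DMF, 60 °C
Reagents that add atoms: benzyl bromide, BrCc1ccccc1
Why: Williamson benzylation of the remaining chelated phenol, which needs the polar solvent and heat; the benzyl ether later withstands amide base, hydroxide and divalent copper and leaves by hydrogenolysis.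

Step 3
Reactants: 3 methyl 2-(benzyloxy)-4-methoxy-6-methylbenzoate; 4 N-methoxy-N-methylbutanamide
Product: 7 methyl 2-(benzyloxy)-4-methoxy-6-(2-oxopentyl)benzoate, via benzylic lithium derivative of the toluate 5 (not isolated), via chelated lithium hemiaminal adduct 6 (not isolated)
Conditions: LiN(iPr)2 (1.2 equiv), THF, −78 °C; then 4, −78 → −40 °C; aq. NH4Cl
Reagents that add atoms: none
Why: Lateral (benzylic) lithiation ortho to the ester gives anion 5, which adds to the Weinreb amide; adduct 6 does not collapse until the quench, so over-addition and base-induced ring closure of the product ketone are avoided (Weinreb ketone synthesis).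

Step 4
Reactants: 7 methyl 2-(benzyloxy)-4-methoxy-6-(2-oxopentyl)benzoate
Product: 8 methyl 2-(benzyloxy)-4-methoxy-6-[(2-propyl-1,3-dioxolan-2-yl)methyl]benzoate
Conditions: (Me3SiOCH2)2 (1.5 equiv), Me3SiOTf (5 mol %), CH2Cl2, −78 → −20 °C; then pyridine, aq. NaHCO3
Reagents that add atoms: 1,2-bis(trimethylsilyloxy)ethane, C[Si](C)(C)OCCO[Si](C)(C)C
Why: Silyl-transfer ketalisation runs cold and without free protic acid or heat, so the keto ester should be masked before enol lactonisation to the isocoumarin can compete; formation of the disiloxane makes the step irreversible.

Step 5
Reactants: 8 methyl 2-(benzyloxy)-4-methoxy-6-[(2-propyl-1,3-dioxolan-2-yl)methyl]benzoate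
Product: 9 2-(benzyloxy)-4-methoxy-6-[(2-propyl-1,3-dioxolan-2-yl)methyl]benzoic acid
Conditions: KOH (10 equiv), DMSO/H2O (4:1), 80 °C; then 1 M HCl to pH 4, 0 °C
Reagents that add atoms: potassium hydroxide, [K+].[OH-]
Why: Saponification of a doubly ortho-substituted methyl benzoate is slow but should proceed with poorly solvated hydroxide in aqueous DMSO; the dioxolane and benzyl ether are inert to base, and cold acidification only to pH 4 should keep the ketal intact, the dried acid being used at once.

Step 6
Reactants: 10 2-methoxy-6-methylbenzoic acid; 11 1-bromobutane
Product: 13 2-methoxy-6-pentylbenzoic acid, via dilithio carboxylate benzylic dianion 12 (not isolated)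
Conditions: LiN(iPr)2 (2.2 equiv), THF, −78 → 0 °C; then 11 (1.2 equiv), −78 °C → rt; 1 M HCl
Reagents that add atoms: none
Why: Two equivalents of amide base give the carboxylate/benzylic dianion 12 (lateral lithiation), whose carbanion is alkylated by the primary bromide in an SN2 reaction while the carboxylate stays unreactive, extending methyl to pentyl in one operation.

Step 7
Reactants: 13 2-methoxy-6-pentylbenzoic acid
Product: 14 (3,5-dimethylphenyl)methyl 2-methoxy-6-pentylbenzoate
Conditions: 1-(bromomethyl)-3,5-dimethylbenzene (1.1 equiv), K2CO3 (1.5 equiv), DMF, rt → 40 °C
Reagents that add atoms: 1-(bromomethyl)-3,5-dimethylbenzene, Cc1cc(C)cc(CBr)c1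
Why: O-Alkylation of the carboxylate (SN2 at the benzylic bromide) is indifferent to crowding around the acyl carbon; the resulting ester is hydrogenolysable like a benzyl ester but has no aromatic C–H without an ortho substituent.

Step 8
Reactants: 14 (3,5-dimethylphenyl)methyl 2-methoxy-6-pentylbenzoate
Product: 16 [4-{[(3,5-dimethylphenyl)methoxy]carbonyl}-3-methoxy-5-pentylphenyl]boronic acid, via aryl pinacol boronate 15 (not isolated)
Conditions: [Ir(OMe)(cod)]2 (1.5 mol %), 4,4′-di-tert-butyl-2,2′-bipyridine (3 mol %), B2pin2 (1.0 equiv), THF, 80 °C; then NaIO4 (3 equiv), NH4OAc (3 equiv), acetone/H2O, rt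
Reagents that add atoms: bis(pinacolato)diboron, CC1(C)OB(OC1(C)C)B1OC(C)(C)C(C)(C)O1; water, O
Why: Iridium-catalysed C–H borylation with a bipyridine ligand is sterically governed and should touch only a C–H with no ortho substituent, which in 14 is C4–H of ring B alone (C3–H and C5–H each have one ortho group and every C–H of the ester aryl ring has two); periodate then destroys the pinacol released by hydrolysis and gives the free boronic acid in the same flask.

Step 9
Reactants: 9 2-(benzyloxy)-4-methoxy-6-[(2-propyl-1,3-dioxolan-2-yl)methyl]benzoic acid; 16 [4-{[(3,5-dimethylphenyl)methoxy]carbonyl}-3-methoxy-5-pentylphenyl]boronic acid (2 equiv)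
Product: 17 (3,5-dimethylphenyl)methyl 4-{2-(benzyloxy)-4-methoxy-6-[(2-propyl-1,3-dioxolan-2-yl)methyl]benzoyloxy}-2-methoxy-6-pentylbenzoate
Conditions: Cu(OTf)2 (40 mol %), urea (1 equiv), powdered 4 Å molecular sieves, EtOAc, 60 °C, dry air
Reagents that add atoms: none
Why: The carboxylate of 9 binds divalent copper, the aryl group of 16 passes from boron to copper, oxidation gives a trivalent copper aryl carboxylate, and C–O reductive elimination releases the aryl ester and monovalent copper, which air returns to the divalent state. The closest known reaction type is the Chan–Lam–Evans O-arylation of carboxylic acids with arylboronic acids under Cu(OTf)2 with urea as ligand. No ring is closed and no stereocentre is formed. The step needs chemoselective O-arylation of the carboxylate: with the C2 hydroxyl benzylated and the ketone held as a dioxolane, the carboxylate is the only O–H nucleophile in either partner. The site on ring B is fixed by the boron placed at C4 in step 8. Because bonding occurs at the carboxylate oxygen, the crowded acyl carbon is neither attacked nor activated, so the two ortho substituents should not retard the union and no acyl derivative exists that could collapse to an isocoumarin. Sieves and dry air limit protodeboronation and phenol formation, the excess of 16 covers what is lost that way, and the benzyl-type ester, benzyl ether and dioxolane are expected to tolerate the weakly acidic medium.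

Step 10
Reactants: 17 (3,5-dimethylphenyl)methyl 4-{2-(benzyloxy)-4-methoxy-6-[(2-propyl-1,3-dioxolan-2-yl)methyl]benzoyloxy}-2-methoxy-6-pentylbenzoate
Product: 18 (3,5-dimethylphenyl)methyl 4-[2-(benzyloxy)-4-methoxy-6-(2-oxopentyl)benzoyloxy]-2-methoxy-6-pentylbenzoate
Conditions: 2 M aq. HCl, THF, 0 °C → rt
Reagents that add atoms: water, O
Why: Acid-catalysed ketal hydrolysis through the oxocarbenium ion; dilute acid at room temperature should leave both esters and the benzyl ether untouched, and a short exposure is meant to keep the freed ketone from enolising onto the aryl ester.

Step 11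
Reactants: 18 (3,5-dimethylphenyl)methyl 4-[2-(benzyloxy)-4-methoxy-6-(2-oxopentyl)benzoyloxy]-2-methoxy-6-pentylbenzoate
Product: 19 4-[2-hydroxy-4-methoxy-6-(2-oxopentyl)benzoyloxy]-2-methoxy-6-pentylbenzoic acid
Conditions: H2 (1 atm), 10% Pd/C, EtOAc, rt
Reagents that add atoms: none
Why: Heterogeneous hydrogenolysis should cleave both benzylic C–O bonds (aryl benzyl ether and 3,5-dimethylbenzyl ester) under neutral conditions; the saturated ketone, the aryl ester and the arene rings are not reduced at one atmosphere.

## Compound list

1 | methyl orsellinate (methyl 2,4-dihydroxy-6-methylbenzoate) | COC(=O)c1c(C)cc(O)cc1O | starting material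
2 | methyl 2-hydroxy-4-methoxy-6-methylbenzoate | COC(=O)c1c(C)cc(OC)cc1O | intermediate
3 | methyl 2-(benzyloxy)-4-methoxy-6-methylbenzoate | COC(=O)c1c(C)cc(OC)cc1OCc1ccccc1 | intermediate
4 | N-methoxy-N-methylbutanamide | CCCC(=O)N(C)OC | starting material
5 | benzylic lithium derivative of 3 (methyl 2-(benzyloxy)-6-(lithiomethyl)-4-methoxybenzoate) | [Li]Cc1cc(OC)cc(OCc2ccccc2)c1C(=O)OC | intermediate
6 | lithium hemiaminal adduct of 5 and 4 | CCCC(O[Li])(Cc1cc(OC)cc(OCc2ccccc2)c1C(=O)OC)N(C)OC | intermediate
7 | methyl 2-(benzyloxy)-4-methoxy-6-(2-oxopentyl)benzoate | CCCC(=O)Cc1cc(OC)cc(OCc2ccccc2)c1C(=O)OC | intermediate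
8 | methyl 2-(benzyloxy)-4-methoxy-6-[(2-propyl-1,3-dioxolan-2-yl)methyl]benzoate | CCCC1(Cc2cc(OC)cc(OCc3ccccc3)c2C(=O)OC)OCCO1 | intermediate
9 | 2-(benzyloxy)-4-methoxy-6-[(2-propyl-1,3-dioxolan-2-yl)methyl]benzoic acid | CCCC1(Cc2cc(OC)cc(OCc3ccccc3)c2C(=O)O)OCCO1 | intermediate
10 | 2-methoxy-6-methylbenzoic acid | Cc1cccc(OC)c1C(=O)O | starting material
11 | 1-bromobutane | CCCCBr | starting material
12 | dilithio dianion of 10 (lithium 2-(lithiomethyl)-6-methoxybenzoate) | [Li]Cc1cccc(OC)c1C(=O)O[Li] | intermediate
13 | 2-methoxy-6-pentylbenzoic acid | CCCCCc1cccc(OC)c1C(=O)O | intermediate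
14 | (3,5-dimethylphenyl)methyl 2-methoxy-6-pentylbenzoate | CCCCCc1cccc(OC)c1C(=O)OCc1cc(C)cc(C)c1 | intermediate
15 | (3,5-dimethylphenyl)methyl 2-methoxy-6-pentyl-4-(4,4,5,5-tetramethyl-1,3,2-dioxaborolan-2-yl)benzoate | CCCCCc1cc(B2OC(C)(C)C(C)(C)O2)cc(OC)c1C(=O)OCc1cc(C)cc(C)c1 | intermediate
16 | [4-{[(3,5-dimethylphenyl)methoxy]carbonyl}-3-methoxy-5-pentylphenyl]boronic acid | CCCCCc1cc(B(O)O)cc(OC)c1C(=O)OCc1cc(C)cc(C)c1 | intermediate
17 | (3,5-dimethylphenyl)methyl 4-{2-(benzyloxy)-4-methoxy-6-[(2-propyl-1,3-dioxolan-2-yl)methyl]benzoyloxy}-2-methoxy-6-pentylbenzoate | CCCCCc1cc(OC(=O)c2c(OCc3ccccc3)cc(OC)cc2CC2(CCC)OCCO2)cc(OC)c1C(=O)OCc1cc(C)cc(C)c1 | intermediate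
18 | (3,5-dimethylphenyl)methyl 4-[2-(benzyloxy)-4-methoxy-6-(2-oxopentyl)benzoyloxy]-2-methoxy-6-pentylbenzoate | CCCCCc1cc(OC(=O)c2c(OCc3ccccc3)cc(OC)cc2CC(=O)CCC)cc(OC)c1C(=O)OCc1cc(C)cc(C)c1 | intermediate
19 | 4-[2-hydroxy-4-methoxy-6-(2-oxopentyl)benzoyloxy]-2-methoxy-6-pentylbenzoic acid | CCCCCc1cc(OC(=O)c2c(O)cc(OC)cc2CC(=O)CCC)cc(OC)c1C(=O)O | target

## Step count and risks

Total step count: 11. Longest linear sequence: 8 steps (steps 1–5, 9, 10 and 11, from methyl orsellinate 1). The ring B branch (steps 6–8) joins at step 9.

**Step 9 (key step).** The most likely failure is protodeboronation and oxidative hydroxylation or homocoupling of 16 running faster than aryl transfer to the crowded copper carboxylate, so that conversion of 9 stalls. A second danger is opening of the dioxolane by the Lewis-acidic copper salt together with water released from the boronic acid. The resulting keto acid would close to its lactol and drop out of the coupling. Copper-promoted loss of CO2 from the electron-rich 2,6-disubstituted acid is a lesser risk at 60 °C.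

Fallback: return to acyl substitution, but through the smallest activated acyl group and with the ketone still masked. Boronic acid 16 would be oxidised (H2O2, aq. NaHCO3, THF) to (3,5-dimethylphenyl)methyl 4-hydroxy-2-methoxy-6-pentylbenzoate F1. Acid 9 would be converted with cyanuric fluoride and pyridine in CH2Cl2 into 2-(benzyloxy)-4-methoxy-6-[(2-propyl-1,3-dioxolan-2-yl)methyl]benzoyl fluoride F2. Acylation of the potassium phenoxide of F1 (K2CO3, MeCN, 50 °C) by F2 should give 17, where the route is rejoined. The basic medium spares the ketal, and the ketal in turn prevents isocoumarin formation from the acyl fluoride.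

**Step 10.** The risk is enol lactonisation. The ketone released beside the aryl ester can enolise toward the benzylic CH2 and attack the depside carbonyl through oxygen, expelling ring B as a phenol. The acid that opens the ketal also promotes this.

Fallback: reverse the order of unmasking. Hydrogenolysis of 17 (H2, 10% Pd/C, EtOAc) would first give 4-{2-hydroxy-4-methoxy-6-[(2-propyl-1,3-dioxolan-2-yl)methyl]benzoyloxy}-2-methoxy-6-pentylbenzoic acid F3. The dioxolane would then be removed by exchange with dry acetone under catalytic pyridinium p-toluenesulfonate at 40 °C, giving 19 directly. The ketone then appears only in the target itself, where the chelated C2 hydroxyl conjugates with the depside carbonyl and deactivates it, and no mineral acid is present.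

**Step 5.** Hydroxide attack at the doubly screened acyl carbon may stall. Forcing it further would put the benzyl ether at risk and, on work-up, the ketal.

Fallback: move the site of attack from the acyl carbon to the ester methyl group. Treating 8 with NaSEt in DMF at 60 °C should cleave the O–CH3 bond by SN2 displacement. Acidification to pH 4 then gives 9. This detour passes through no compound outside the route (F0). Aryl methyl ethers react with thiolate only at considerably higher temperature.

**Step 8.** The borylation itself is expected to be site-selective. The weak point is the one-flask release of the boronic acid: incomplete oxidative removal of pinacol, or partial oxidation of the C–B bond by periodate, would leave a mixture that cannot be dosed reliably into step 9. Slow borylation at the methyl groups of the ester is a lesser risk.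

Fallback: isolate 15 by filtration through silica and convert it with KHF2 in aqueous methanol into potassium [4-{[(3,5-dimethylphenyl)methoxy]carbonyl}-3-methoxy-5-pentylphenyl]trifluoroborate F4, purified by crystallisation. Hydrolysis with Me3SiCl and water in MeCN would then give 16, where the route is rejoined.

## Further compounds

F1 | step 9 | (3,5-dimethylphenyl)methyl 4-hydroxy-2-methoxy-6-pentylbenzoate | CCCCCc1cc(O)cc(OC)c1C(=O)OCc1cc(C)cc(C)c1
F2 | step 9 | 2-(benzyloxy)-4-methoxy-6-[(2-propyl-1,3-dioxolan-2-yl)methyl]benzoyl fluoride | CCCC1(Cc2cc(OC)cc(OCc3ccccc3)c2C(F)=O)OCCO1
F3 | step 10 | 4-{2-hydroxy-4-methoxy-6-[(2-propyl-1,3-dioxolan-2-yl)methyl]benzoyloxy}-2-methoxy-6-pentylbenzoic acid | CCCCCc1cc(OC(=O)c2c(O)cc(OC)cc2CC2(CCC)OCCO2)cc(OC)c1C(=O)O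
F0 | step 5 | none | none
F4 | step 8 | potassium [4-{[(3,5-dimethylphenyl)methoxy]carbonyl}-3-methoxy-5-pentylphenyl]trifluoroborate | CCCCCc1cc([B-](F)(F)F)cc(OC)c1C(=O)OCc1cc(C)cc(C)c1.[K+]
A1 | alternative 1 | 2-(benzyloxy)-4-methoxybenzoic acid | COc1ccc(C(=O)O)c(OCc2ccccc2)c1
A2 | alternative 1 | 1-[dimethyl(oxo)-λ6-sulfanylidene]pentan-2-one | CCCC(=O)C=S(C)(C)=O
A3 | alternative 1 | 8-(benzyloxy)-6-methoxy-3-propyl-1H-isochromen-1-one | CCCC1=Cc2cc(OC)cc(OCc3ccccc3)c2C(=O)O1
A4 | alternative 2 | 1,1-dimethoxy-3-(trimethylsilyloxy)buta-1,3-diene | COC(OC)=CC(=C)O[Si](C)(C)C
A5 | alternative 2 | benzyl oct-2-ynoate | CCCCCC#CC(=O)OCc1ccccc1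
A6 | alternative 2 | benzyl 4-hydroxy-2-methoxy-6-pentylbenzoate | CCCCCc1cc(O)cc(OC)c1C(=O)OCc1ccccc1
A7 | alternative 3 | 1,3-dimethoxy-1-(trimethylsilyloxy)buta-1,3-diene | COC(=C)C=C(OC)O[Si](C)(C)C
A8 | alternative 3 | benzyl 2-methoxy-6-pentyl-4-{[4-(2-propyl-1,3-dioxolan-2-yl)but-2-ynoyl]oxy}benzoate | CCCCCc1cc(OC(=O)C#CCC2(CCC)OCCO2)cc(OC)c1C(=O)OCc1ccccc1
A9 | alternative 3 | benzyl 4-{2-hydroxy-4-methoxy-6-[(2-propyl-1,3-dioxolan-2-yl)methyl]benzoyloxy}-2-methoxy-6-pentylbenzoate | CCCCCc1cc(OC(=O)c2c(O)cc(OC)cc2CC2(CCC)OCCO2)cc(OC)c1C(=O)OCc1ccccc1
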